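**Retrosynthetic overview**

- Numbering: the upper 4-arylflavan-3-ol is O1, C2, C3, C4 (rings A, B, C); the lower flavan-3,4-diol is primed (benzo ring D, catechol ring E, pyran ring F); the halves are joined C4–C6'.
- The route rests on C4' of ring F, a benzylic carbinol carbon para to the C7' oxygen and ortho to O1' of ring D. It ionises readily, and its OH must be cis to the C3' OH, which a five-membered ring fused across C3'–C4' guarantees.
- Disconnections: (a) C4'–O, by capture of the C4' cation with the C3' tert-butyl carbonate (23 to 24); (b) C4–C6' and C3–O, by syn-arylboration/oxidation of flav-3-ene 7 with aryl bromide 18; (c) both flavenes from chromones 2 and 11 by asymmetric conjugate addition of boronic acid 3.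
- Ring order: ring C is present in chromone 1 and ring F is closed in step 6; rings B and E are attached in steps 2 and 7; the dioxolanone is closed in step 16 and opened in step 17.

Key step: step 16

Assumption: the (R)-pyridinooxazoline ligand is taken to give the (2S)-flavanones, by analogy with the facial preference of this catalyst on cyclic enones; if the sense proves opposite, the ligand antipode is used.

**Route**

Step 1
Reactants: 1 7-hydroxychromone
Product: 2 7-(benzyloxy)-4H-chromen-4-one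
Conditions: BnBr, K2CO3, DMF, 50 °C
Reagents that add atoms: benzyl bromide, BrCc1ccccc1
Why: Williamson etherification of the acidic 7-phenol, with no stereocentre involved.

Step 2
Reactants: 2 7-(benzyloxy)-4H-chromen-4-one; 3 3,4-bis(benzyloxy)phenylboronic acid
Product: 4 (S)-7-(benzyloxy)-2-[3,4-bis(benzyloxy)phenyl]chroman-4-one
Conditions: Pd(OCOCF3)2 (5 mol%), (R)-4-tert-butyl-2-(pyridin-2-yl)-4,5-dihydrooxazole (6 mol%), NH4PF6, H2O, ClCH2CH2Cl, 60 °C; recrystallise
Reagents that add atoms: none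
Why: Asymmetric conjugate addition of an arylboronic acid to a chromone under cationic divalent palladium–pyridinooxazoline catalysis, in which the tert-butyl group of the ligand selects the enone face and should set C2 as S.

Step 3
Reactants: 4 (S)-7-(benzyloxy)-2-[3,4-bis(benzyloxy)phenyl]chroman-4-one
Product: 5 (2S,4S)-7-(benzyloxy)-2-[3,4-bis(benzyloxy)phenyl]chroman-4-ol
Conditions: NaBH4, THF/MeOH, 0 °C
Reagents that add atoms: none
Why: Hydride reduction of the aryl ketone, expected to give the 2,4-cis alcohol by axial delivery; the C4 configuration is removed in the next step and C2 is not touched.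

Step 4
Reactants: 5 (2S,4S)-7-(benzyloxy)-2-[3,4-bis(benzyloxy)phenyl]chroman-4-ol
Product: 7 (S)-7-(benzyloxy)-2-[3,4-bis(benzyloxy)phenyl]-2H-chromene, via C4 mesylate 6 (not isolated)
Conditions: MsCl, Et3N, CH2Cl2, 0 to 40 °C
Reagents that add atoms: none
Why: Sulfonylation followed by amine-mediated elimination (dehydration) of the activated benzylic mesylate; acid is avoided because the allylic, benzylic C2–O1 bond of the flavene would ionise and racemise C2.

Step 5
Reactants: 8 1-(5-bromo-2,4-dihydroxyphenyl)ethanone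
Product: 9 1-[4-(benzyloxy)-5-bromo-2-hydroxyphenyl]ethanone
Conditions: BnBr (1 equiv), K2CO3, acetone, reflux
Reagents that add atoms: benzyl bromide, BrCc1ccccc1
Why: Williamson etherification selective for the 4-hydroxyl, since the 2-hydroxyl is held in a hydrogen bond to the ketone.

Step 6
Reactants: 9 1-[4-(benzyloxy)-5-bromo-2-hydroxyphenyl]ethanone
Product: 11 7-(benzyloxy)-6-bromo-4H-chromen-4-one, via enaminone 10 (not isolated)
Conditions: Me2NCH(OMe)2, toluene, 100 °C; then HCl (aq.), CH2Cl2, 25 °C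
Reagents that add atoms: N,N-dimethylformamide dimethyl acetal, COC(OC)N(C)C
Why: Enaminone formation and acid-mediated cyclisation with loss of dimethylamine, the standard chromone synthesis from 2-hydroxyacetophenones, closes the future ring F with the bromine already at C6.

Step 7
Reactants: 11 7-(benzyloxy)-6-bromo-4H-chromen-4-one; 3 3,4-bis(benzyloxy)phenylboronic acid
Product: 12 (S)-7-(benzyloxy)-2-[3,4-bis(benzyloxy)phenyl]-6-bromochroman-4-one
Conditions: Pd(OCOCF3)2 (5 mol%), (R)-4-tert-butyl-2-(pyridin-2-yl)-4,5-dihydrooxazole (6 mol%), NH4PF6, H2O, ClCH2CH2Cl, 60 °C; recrystallise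
Reagents that add atoms: none
Why: The same asymmetric conjugate addition as in step 2 should set C2 as S; the cycle stays at divalent palladium, so the aryl bromide should not be attacked.

Step 8
Reactants: 12 (S)-7-(benzyloxy)-2-[3,4-bis(benzyloxy)phenyl]-6-bromochroman-4-one
Product: 13 (2S,4S)-7-(benzyloxy)-2-[3,4-bis(benzyloxy)phenyl]-6-bromochroman-4-ol
Conditions: NaBH4, THF/MeOH, 0 °C
Reagents that add atoms: none
Why: Hydride reduction of the ketone as in step 3; the aryl bromide is inert to NaBH4.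

Step 9
Reactants: 13 (2S,4S)-7-(benzyloxy)-2-[3,4-bis(benzyloxy)phenyl]-6-bromochroman-4-ol
Product: 15 (S)-7-(benzyloxy)-2-[3,4-bis(benzyloxy)phenyl]-6-bromo-2H-chromene, via C4 mesylate 14 (not isolated)
Conditions: MsCl, Et3N, CH2Cl2, 0 to 40 °C
Reagents that add atoms: none
Why: Mesylation and base-mediated elimination as in step 4, again without acid so that C2 keeps its configuration.

Step 10
Reactants: 15 (S)-7-(benzyloxy)-2-[3,4-bis(benzyloxy)phenyl]-6-bromo-2H-chromene
Product: 17 (2R,3S,4R)-7-(benzyloxy)-2-[3,4-bis(benzyloxy)phenyl]-6-bromo-4-methoxychroman-3-ol, via flavene oxide 16 (not isolated)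
Conditions: dimethyldioxirane, acetone/CH2Cl2, −20 °C; then MeOH, pyridinium p-toluenesulfonate (cat.), −20 to 0 °C
Reagents that add atoms: dimethyldioxirane, CC1(C)OO1; methanol, CO
Why: Epoxidation on the alkene face opposite the C2 aryl group should set C3 (2,3-trans), and acid-catalysed epoxide opening by methanol at the benzylic C4 gives the 4-methyl ether; the C4 configuration is unimportant because step 16 is stereoconvergent.

Step 11
Reactants: 17 (2R,3S,4R)-7-(benzyloxy)-2-[3,4-bis(benzyloxy)phenyl]-6-bromo-4-methoxychroman-3-ol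
Product: 18 (2R,3S,4R)-7-(benzyloxy)-2-[3,4-bis(benzyloxy)phenyl]-6-bromo-3-(tert-butyldimethylsilyloxy)-4-methoxychromane
Conditions: TBSCl, imidazole, DMAP (cat.), DMF, 40 °C
Reagents that add atoms: tert-butyldimethylsilyl chloride, CC(C)(C)[Si](C)(C)Cl
Why: Silyl ether formation under non-acidic conditions gives a C3 protecting group that tolerates the alkoxide base of the coupling and leaves the C4 ether intact.

Step 12
Reactants: 7 (S)-7-(benzyloxy)-2-[3,4-bis(benzyloxy)phenyl]-2H-chromene; 18 (2R,3S,4R)-7-(benzyloxy)-2-[3,4-bis(benzyloxy)phenyl]-6-bromo-3-(tert-butyldimethylsilyloxy)-4-methoxychromane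
Product: 20 hexa-O-benzyl C4–C6' dimer bearing upper C3–OH (2,3-trans-3,4-cis) plus lower C3'–OTBS/C4'–OMe, via C3 boronate 19 (not isolated)
Conditions: B2pin2, NaOtBu, CuCl/1,3-dimesitylimidazolinium chloride (10 mol%), Pd(OAc)2/RuPhos (5 mol%), toluene, 30 °C; then NaBO3·4H2O, THF/H2O, 25 °C
Reagents that add atoms: sodium perborate tetrahydrate, [Na+].[O-]OB=O.O.O.O.O
Why: Cooperative copper/palladium syn-arylboration of a cyclic alkenyl arene: the monovalent copper boryl should add across C3=C4 on the face opposite the C2 aryl group, placing boron at C3 and copper at benzylic C4; stereoretentive transmetalation to the arylpalladium bromide and reductive elimination then form C4–C6' cis to boron, and perborate oxidation replaces boron by hydroxyl with retention.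

Step 13
Reactants: 20 dimer with upper C3–OH, lower C3'–OTBS and C4'–OMe
Product: 21 dimer with upper C3–OAc, lower C3'–OTBS and C4'–OMe
Conditions: Ac2O, pyridine, DMAP (cat.), CH2Cl2, 25 °C
Reagents that add atoms: acetic anhydride, CC(=O)OC(C)=O
Why: DMAP-catalysed acylation of the only free hydroxyl masks the upper C3–OH, so that only C3'–OH is carbonated later; the acetate is removed together with the carbonate in step 17.

Step 14
Reactants: 21 dimer with upper C3–OAc, lower C3'–OTBS and C4'–OMe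
Product: 22 dimer with upper C3–OAc, lower C3'–OH and C4'–OMe
Conditions: TBAF, AcOH, THF, 25 °C
Reagents that add atoms: none
Why: Fluoride-mediated desilylation, buffered with acetic acid so that the acetate is kept and the C4' ether is not ionised.

Step 15
Reactants: 22 dimer with upper C3–OAc, lower C3'–OH and C4'–OMe
Product: 23 dimer with upper C3–OAc, lower C3' tert-butyl carbonate and C4'–OMe (3',4'-trans shown)
Conditions: Boc2O, DMAP, MeCN/CH2Cl2, 25 °C
Reagents that add atoms: di-tert-butyl dicarbonate, CC(C)(C)OC(=O)OC(=O)OC(C)(C)C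
Why: DMAP-catalysed tert-butoxycarbonylation of the single free secondary alcohol installs the neighbouring group for the key step.

Step 16
Reactants: 23 dimer with upper C3–OAc, lower C3' tert-butyl carbonate and C4'–OMe
Product: 24 dimer with upper C3–OAc and cis-fused 3',4'-cyclic carbonate
Conditions: BF3·OEt2, CH2Cl2, −78 to −30 °C; quench Et3N
Reagents that add atoms: none
Why: BF3·OEt2 removes methoxide from C4' of either epimer to give one planar benzylic cation stabilised by the para C7' oxygen and the ortho ring oxygen O1'; the carbonyl oxygen of the C3' tert-butyl carbonate adds to it and the resulting dioxolanylium ion loses 2-methylpropene, which makes the capture irreversible. The closest known reaction type is neighbouring-group capture of benzylic and oxocarbenium cations by tert-butyl carbonates to give cyclic carbonates, as in iodocarbonate cyclisation and in the 1,2-cyclic carbonates formed from 2-O-Boc glycosyl donors. The 1,3-dioxolan-2-one ring closes in a 5-exo-trig mode onto the cationic C4'. The new C4' stereocentre is controlled by the fixed C3' configuration, since the two-atom O–C(=O) bridge can reach the adjacent planar carbon only from the face that carries the C3' oxygen, so the ring fusion is cis. The step needs this cis selectivity and ionisation at C4' alone; the first follows from the tether, and the second from C4' being the only benzylic carbon with an oxygen leaving group, because the upper C4 is a C–H diarylmethine and the C2 and C2' ring ethers lack this double activation at low temperature. The intramolecular trap should also outrun external nucleophiles and elimination, and the upper acetate is too remote to take part.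

Step 17
Reactants: 24 dimer with upper C3–OAc and cis-fused 3',4'-cyclic carbonate
Product: 25 hexa-O-benzyl dimer with free upper C3–OH and lower 3',4'-cis-diol
Conditions: K2CO3, MeOH/THF, 25 °C
Reagents that add atoms: none
Why: Base-catalysed methanolysis (transesterification) cleaves the cyclic carbonate and the acetate at their acyl carbons, so no C–O bond at C3, C3' or C4' is broken and all configurations are retained.

Step 18
Reactants: 25 hexa-O-benzyl dimer with free upper C3–OH and lower 3',4'-cis-diol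
Product: 26 (2R,3S,4S)-2-(3,4-dihydroxyphenyl)-6-[(2R,3S,4S)-2-(3,4-dihydroxyphenyl)-3,7-dihydroxychroman-4-yl]chromane-3,4,7-triol (CNP0280090.1)
Conditions: H2 (1 atm), Pd(OH)2/C, EtOAc/MeOH, 25 °C, stopped as soon as debenzylation is complete; filter under argon, lyophilise
Reagents that add atoms: none
Why: Catalytic hydrogenolysis of the six aryl benzyl ethers; a neutral medium and short contact time should keep the free benzylic C4'–OH and the C4–C6' bond intact.

**Compound list**

1 | 7-hydroxychromone | O=c1ccoc2cc(O)ccc12 | starting material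
2 | 7-(benzyloxy)-4H-chromen-4-one | O=c1ccoc2cc(OCc9ccccc9)ccc12 | intermediate
3 | 3,4-bis(benzyloxy)phenylboronic acid | OB(O)c1ccc(OCc2ccccc2)c(OCc2ccccc2)c1 | starting material
4 | (S)-7-(benzyloxy)-2-[3,4-bis(benzyloxy)phenyl]chroman-4-one | O=C1C[C@@H](c2ccc(OCc9ccccc9)c(OCc9ccccc9)c2)Oc2cc(OCc9ccccc9)ccc12 | intermediate
5 | (2S,4S)-7-(benzyloxy)-2-[3,4-bis(benzyloxy)phenyl]chroman-4-ol | O[C@H]1C[C@@H](c2ccc(OCc9ccccc9)c(OCc9ccccc9)c2)Oc2cc(OCc9ccccc9)ccc12 | intermediate
6 | 4-O-methanesulfonate of 5 (formed in the flask) | CS(=O)(=O)O[C@H]1C[C@@H](c2ccc(OCc9ccccc9)c(OCc9ccccc9)c2)Oc2cc(OCc9ccccc9)ccc12 | intermediate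
7 | (S)-7-(benzyloxy)-2-[3,4-bis(benzyloxy)phenyl]-2H-chromene | C1=C[C@@H](c2ccc(OCc9ccccc9)c(OCc9ccccc9)c2)Oc2cc(OCc9ccccc9)ccc12 | intermediate
8 | 1-(5-bromo-2,4-dihydroxyphenyl)ethanone | CC(=O)c1cc(Br)c(O)cc1O | starting material
9 | 1-[4-(benzyloxy)-5-bromo-2-hydroxyphenyl]ethanone | CC(=O)c1cc(Br)c(OCc9ccccc9)cc1O | intermediate
10 | (E)-1-[4-(benzyloxy)-5-bromo-2-hydroxyphenyl]-3-(dimethylamino)prop-2-en-1-one (formed in the flask) | CN(C)/C=C/C(=O)c1cc(Br)c(OCc9ccccc9)cc1O | intermediate
11 | 7-(benzyloxy)-6-bromo-4H-chromen-4-one | O=c1ccoc2cc(OCc9ccccc9)c(Br)cc12 | intermediate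
12 | (S)-7-(benzyloxy)-2-[3,4-bis(benzyloxy)phenyl]-6-bromochroman-4-one | O=C1C[C@@H](c2ccc(OCc9ccccc9)c(OCc9ccccc9)c2)Oc2cc(OCc9ccccc9)c(Br)cc12 | intermediate
13 | (2S,4S)-7-(benzyloxy)-2-[3,4-bis(benzyloxy)phenyl]-6-bromochroman-4-ol | O[C@H]1C[C@@H](c2ccc(OCc9ccccc9)c(OCc9ccccc9)c2)Oc2cc(OCc9ccccc9)c(Br)cc12 | intermediate
14 | 4-O-methanesulfonate of 13 (formed in the flask) | CS(=O)(=O)O[C@H]1C[C@@H](c2ccc(OCc9ccccc9)c(OCc9ccccc9)c2)Oc2cc(OCc9ccccc9)c(Br)cc12 | intermediate
15 | (S)-7-(benzyloxy)-2-[3,4-bis(benzyloxy)phenyl]-6-bromo-2H-chromene | C1=C[C@@H](c2ccc(OCc9ccccc9)c(OCc9ccccc9)c2)Oc2cc(OCc9ccccc9)c(Br)cc12 | intermediate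
16 | 3,4-epoxide of 15, oxirane on the face opposite the C2 aryl group (formed in the flask) | Brc1cc2c(cc1OCc9ccccc9)O[C@H](c1ccc(OCc9ccccc9)c(OCc9ccccc9)c1)[C@H]1O[C@@H]21 | intermediate
17 | (2R,3S,4R)-7-(benzyloxy)-2-[3,4-bis(benzyloxy)phenyl]-6-bromo-4-methoxychroman-3-ol | Brc1cc2c(cc1OCc9ccccc9)O[C@H](c1ccc(OCc9ccccc9)c(OCc9ccccc9)c1)[C@@H](O)[C@@H]2OC | intermediate
18 | (2R,3S,4R)-7-(benzyloxy)-2-[3,4-bis(benzyloxy)phenyl]-6-bromo-3-(tert-butyldimethylsilyloxy)-4-methoxychromane | Brc1cc2c(cc1OCc9ccccc9)O[C@H](c1ccc(OCc9ccccc9)c(OCc9ccccc9)c1)[C@@H](O[Si](C)(C)C(C)(C)C)[C@@H]2OC | intermediate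
19 | hexa-O-benzyl C4–C6' dimer, upper C3–B(pin) cis to the C4 aryl and trans to the C2 aryl, lower C3'–OTBS and C4'–OMe (formed in the flask) | C(c9ccccc9)Oc1ccc2c(c1)O[C@H](c1ccc(OCc9ccccc9)c(OCc9ccccc9)c1)[C@@H](B3OC(C)(C)C(C)(C)O3)[C@H]2c1cc2c(cc1OCc9ccccc9)O[C@H](c1ccc(OCc9ccccc9)c(OCc9ccccc9)c1)[C@@H](O[Si](C)(C)C(C)(C)C)[C@@H]2OC | intermediate
20 | hexa-O-benzyl dimer, upper unit 2,3-trans-3,4-cis with free C3–OH, lower C3'–OTBS and C4'–OMe | C(c9ccccc9)Oc1ccc2c(c1)O[C@H](c1ccc(OCc9ccccc9)c(OCc9ccccc9)c1)[C@@H](O)[C@H]2c1cc2c(cc1OCc9ccccc9)O[C@H](c1ccc(OCc9ccccc9)c(OCc9ccccc9)c1)[C@@H](O[Si](C)(C)C(C)(C)C)[C@@H]2OC | intermediate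
21 | hexa-O-benzyl dimer, upper C3–OAc, lower C3'–OTBS and C4'–OMe | C(c9ccccc9)Oc1ccc2c(c1)O[C@H](c1ccc(OCc9ccccc9)c(OCc9ccccc9)c1)[C@@H](OC(C)=O)[C@H]2c1cc2c(cc1OCc9ccccc9)O[C@H](c1ccc(OCc9ccccc9)c(OCc9ccccc9)c1)[C@@H](O[Si](C)(C)C(C)(C)C)[C@@H]2OC | intermediate
22 | hexa-O-benzyl dimer, upper C3–OAc, lower C3'–OH and C4'–OMe | C(c9ccccc9)Oc1ccc2c(c1)O[C@H](c1ccc(OCc9ccccc9)c(OCc9ccccc9)c1)[C@@H](OC(C)=O)[C@H]2c1cc2c(cc1OCc9ccccc9)O[C@H](c1ccc(OCc9ccccc9)c(OCc9ccccc9)c1)[C@@H](O)[C@@H]2OC | intermediate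
23 | key-step precursor: hexa-O-benzyl dimer, upper C3–OAc, lower C3' tert-butyl carbonate and C4'–OMe (3',4'-trans shown; the cis epimer converges) | C(c9ccccc9)Oc1ccc2c(c1)O[C@H](c1ccc(OCc9ccccc9)c(OCc9ccccc9)c1)[C@@H](OC(C)=O)[C@H]2c1cc2c(cc1OCc9ccccc9)O[C@H](c1ccc(OCc9ccccc9)c(OCc9ccccc9)c1)[C@@H](OC(=O)OC(C)(C)C)[C@@H]2OC | intermediate
24 | key-step product: hexa-O-benzyl dimer, upper C3–OAc, cis-fused 3',4'-cyclic carbonate | C(c9ccccc9)Oc1ccc2c(c1)O[C@H](c1ccc(OCc9ccccc9)c(OCc9ccccc9)c1)[C@@H](OC(C)=O)[C@H]2c1cc2c(cc1OCc9ccccc9)O[C@H](c1ccc(OCc9ccccc9)c(OCc9ccccc9)c1)[C@@H](O3)[C@H]2OC3=O | intermediate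
25 | hexa-O-benzyl dimer with free upper C3–OH and lower 3',4'-cis-diol | C(c9ccccc9)Oc1ccc2c(c1)O[C@H](c1ccc(OCc9ccccc9)c(OCc9ccccc9)c1)[C@@H](O)[C@H]2c1cc2c(cc1OCc9ccccc9)O[C@H](c1ccc(OCc9ccccc9)c(OCc9ccccc9)c1)[C@@H](O)[C@H]2O | intermediate
26 | (2R,3S,4S)-2-(3,4-dihydroxyphenyl)-6-[(2R,3S,4S)-2-(3,4-dihydroxyphenyl)-3,7-dihydroxychroman-4-yl]chromane-3,4,7-triol (CNP0280090.1) | Oc1ccc2c(c1)O[C@H](c1ccc(O)c(O)c1)[C@@H](O)[C@H]2c1cc2c(cc1O)O[C@H](c1ccc(O)c(O)c1)[C@@H](O)[C@H]2O | target

**Step count and risks**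

Total step count: 18. Longest linear sequence: 14 steps (steps 5 to 18).

Steps most likely to fail:

1. Step 12 (arylboration/oxidation). Oxidative addition and transmetalation with the hindered, electron-rich bromide may be slow, so that protoboration of the flavene or direct borylation of the bromide takes over. The copper-to-palladium transfer may also proceed with inversion and erode the syn relationship, and the facial bias at C3 may be insufficient. The fallback separates the two bond formations; it sets out from 7 (with 18) and rejoins the route at 19. Syn-diboration of 7 with B2pin2 under Pt(dba)2 catalysis (toluene, 50 °C), on the face opposite the C2 aryl group, should give the 2,3-trans-3,4-cis-3,4-bis(pinacolboryl)flavan F1. Its benzylic C4–B bond alone is then coupled with bromide 18 under the stereoretentive Suzuki–Miyaura conditions for secondary benzylic boronates (Pd2(dba)3, PPh3, Ag2O, 1,2-dimethoxyethane, 80 °C). This gives boronate 19, which is oxidised with NaBO3·4H2O as in step 12.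

2. Step 16 (key step). The Lewis acid may strip the tert-butyl group from the carbonate before C4' ionises, leaving no irreversible trap; the cation may instead lose the C3' proton or be intercepted intermolecularly by an electron-rich ring. The fallback sets the cis-diol by reagent control before the coupling; it sets out from 15 (with 7) and rejoins the route at 25. Dihydroxylation of 15 with OsO4 (cat.) and N-methylmorpholine N-oxide in acetone/H2O, on the face opposite the C2 aryl group, should give (2R,3S,4S)-7-(benzyloxy)-2-[3,4-bis(benzyloxy)phenyl]-6-bromochromane-3,4-diol F2. Silylation with tert-butyldimethylsilyl triflate and 2,6-lutidine (CH2Cl2, −78 °C) gives the bis-silyl ether F3. Arylboration of 7 with F3 under the conditions of step 12 gives the dimer boronate F4, and NaBO3·4H2O oxidises it to the dimer alcohol F5. TBAF in THF then removes both silyl groups to give 25.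

3. Step 7 (asymmetric conjugate addition to the bromochromone). Enantioselectivity may be incomplete, the electron-rich boronic acid may protodeboronate faster than it transmetalates, and any zerovalent palladium formed by catalyst decay may insert into the C–Br bond. The fallback uses condensation and kinetic resolution; it sets out from 9 and rejoins the route at 12. Claisen–Schmidt condensation of 9 with commercial 3,4-bis(benzyloxy)benzaldehyde (KOH, EtOH) gives the 2'-hydroxychalcone F6. Oxa-Michael cyclisation (NaOAc, EtOH, reflux) gives the racemic flavanone F7. Asymmetric transfer hydrogenation with RuCl[(R,R)-TsDPEN](p-cymene) and HCO2H/Et3N, run to just past half conversion, should reduce the (2R)-enantiomer to the (2R,4R)-flavan-4-ol F8 and leave the (S)-ketone 12, which is separated by chromatography.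

**Further compounds**

F1 | step 12 | 2,3-trans-3,4-cis-7-(benzyloxy)-2-[3,4-bis(benzyloxy)phenyl]-3,4-bis(pinacolboryl)chromane | C(c9ccccc9)Oc1ccc2c(c1)O[C@H](c1ccc(OCc9ccccc9)c(OCc9ccccc9)c1)[C@@H](B3OC(C)(C)C(C)(C)O3)[C@H]2B1OC(C)(C)C(C)(C)O1
F2 | step 16 | (2R,3S,4S)-7-(benzyloxy)-2-[3,4-bis(benzyloxy)phenyl]-6-bromochromane-3,4-diol | Brc1cc2c(cc1OCc9ccccc9)O[C@H](c1ccc(OCc9ccccc9)c(OCc9ccccc9)c1)[C@@H](O)[C@H]2O
F3 | step 16 | 3,4-bis-O-(tert-butyldimethylsilyl) ether of F2 | Brc1cc2c(cc1OCc9ccccc9)O[C@H](c1ccc(OCc9ccccc9)c(OCc9ccccc9)c1)[C@@H](O[Si](C)(C)C(C)(C)C)[C@H]2O[Si](C)(C)C(C)(C)C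
F4 | step 16 | hexa-O-benzyl dimer, upper C3–B(pin), lower 3',4'-cis-bis(OTBS) | C(c9ccccc9)Oc1ccc2c(c1)O[C@H](c1ccc(OCc9ccccc9)c(OCc9ccccc9)c1)[C@@H](B3OC(C)(C)C(C)(C)O3)[C@H]2c1cc2c(cc1OCc9ccccc9)O[C@H](c1ccc(OCc9ccccc9)c(OCc9ccccc9)c1)[C@@H](O[Si](C)(C)C(C)(C)C)[C@H]2O[Si](C)(C)C(C)(C)C
F5 | step 16 | hexa-O-benzyl dimer, upper C3–OH, lower 3',4'-cis-bis(OTBS) | C(c9ccccc9)Oc1ccc2c(c1)O[C@H](c1ccc(OCc9ccccc9)c(OCc9ccccc9)c1)[C@@H](O)[C@H]2c1cc2c(cc1OCc9ccccc9)O[C@H](c1ccc(OCc9ccccc9)c(OCc9ccccc9)c1)[C@@H](O[Si](C)(C)C(C)(C)C)[C@H]2O[Si](C)(C)C(C)(C)C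
F6 | step 7 | (E)-1-[4-(benzyloxy)-5-bromo-2-hydroxyphenyl]-3-[3,4-bis(benzyloxy)phenyl]prop-2-en-1-one | O=C(/C=C/c1ccc(OCc9ccccc9)c(OCc9ccccc9)c1)c1cc(Br)c(OCc9ccccc9)cc1O
F7 | step 7 | racemic 7-(benzyloxy)-2-[3,4-bis(benzyloxy)phenyl]-6-bromochroman-4-one | O=C1CC(c2ccc(OCc9ccccc9)c(OCc9ccccc9)c2)Oc2cc(OCc9ccccc9)c(Br)cc12
F8 | step 7 | (2R,4R)-7-(benzyloxy)-2-[3,4-bis(benzyloxy)phenyl]-6-bromochroman-4-ol | O[C@@H]1C[C@H](c2ccc(OCc9ccccc9)c(OCc9ccccc9)c2)Oc2cc(OCc9ccccc9)c(Br)cc12
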